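**Retrosynthetic overview**

1. The C40 chain is closed last at C14–C15 by Pd-catalysed coupling of a C19 alkenylalane (end group plus C7–C14) with a C21 chloroheptaene (C15 to the open-chain end). Each trisubstituted E-alkene comes from Zr-catalysed methylalumination of a terminal alkyne; the CH=CH spacers come from (E)-1,2-dichloroethene and TMS-acetylene.
2. Open-chain half: 5-bromo-2-methylpent-2-ene plus acetylide gives a C8 enyne, which is extended by two C4 cycles and one C2 cap.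
3. End group: the cyclopentane carbaldehyde (C7 = CHO) comes from the key step, an iodide-relayed semipinacol ring contraction (six- to five-membered) of a 2,3-epoxy-1-silyloxycyclohexane.
4. That epoxy silyl ether comes from MeMgBr addition to the trans-epoxide of (R)-4-isopropenylcyclohex-2-enone, made by desymmetrising deprotonation of 4-isopropenylcyclohexanone (Diels–Alder of 2-silyloxybutadiene with methyl vinyl ketone, then methylenation).
5. Ring order: cyclohexene (Diels–Alder), then oxirane, then cyclopentane (ring contraction); the cyclopentane is the only ring kept.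

Assumption: the sense of induction of the chiral lithium amide in step 3 is taken from its behaviour with 4-tert-butylcyclohexanone, as recalled ((R,R)-amide gives the (S)-enol derivative), so the (S,S)-amide is used; if it proves opposite, the (R,R)-amide is used.

**Step 1**
Reactants: 1 2-(trimethylsilyloxy)buta-1,3-diene; 2 but-3-en-2-one
Product: 3 rac-1-[4-(trimethylsilyloxy)cyclohex-3-en-1-yl]ethan-1-one
Conditions: toluene, hydroquinone (cat.), 110 °C, sealed tube
Reagents that add atoms: none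
Why: Thermal Diels–Alder reaction in which the 2-silyloxy diene directs the acetyl group 1,4 to the silyloxy carbon; the racemic stereocentre is erased at ketone 5.

**Step 2**
Reactants: 3 rac-1-[4-(trimethylsilyloxy)cyclohex-3-en-1-yl]ethan-1-one
Product: 5 4-(prop-1-en-2-yl)cyclohexan-1-one, via silyl enol ether 4 (not isolated)
Conditions: Ph3PCH3Br, n-BuLi, THF, 0 °C to rt; then 1 M HCl, THF, 0 °C
Reagents that add atoms: methyltriphenylphosphonium bromide, C[P+](c1ccccc1)(c1ccccc1)c1ccccc1.[Br-]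
Why: Wittig methylenation of the methyl ketone (the silyl enol ether is inert to the ylide), then acid hydrolysis of the enol ether to the symmetric ketone.

**Step 3**
Reactants: 5 4-(prop-1-en-2-yl)cyclohexan-1-one
Product: 7 (4R)-4-(prop-1-en-2-yl)cyclohex-2-en-1-one, via lithium enolate 6 (not isolated)
Conditions: (S,S)-bis(1-phenylethyl)amine, n-BuLi, LiCl, THF, −78 °C; then PhS(Cl)=N-t-Bu, −78 °C to rt
Reagents that add atoms: none
Why: Enantiotopic-proton-selective deprotonation by the C2-symmetric lithium amide (chiral-base desymmetrisation, expected about 90% ee) sets C4 as R, and the enolate is dehydrogenated in the same flask by the Mukaiyama sulfinimidoyl chloride (sulfenylation, then syn-elimination).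

**Step 4**
Reactants: 7 (4R)-4-(prop-1-en-2-yl)cyclohex-2-en-1-one
Product: 8 (1S,5S,6S)-5-(prop-1-en-2-yl)-7-oxabicyclo[4.1.0]heptan-2-one
Conditions: 30% H2O2, NaOH (0.2 equiv), MeOH, −10 to 0 °C
Reagents that add atoms: hydrogen peroxide, OO
Why: Weitz–Scheffer nucleophilic epoxidation; hydroperoxide adds to C3 anti to the C4 isopropenyl group, so the oxirane is trans to isopropenyl, and the isolated isopropenyl alkene does not react with the nucleophilic oxidant.

**Step 5**
Reactants: 8 (1S,5S,6S)-5-(prop-1-en-2-yl)-7-oxabicyclo[4.1.0]heptan-2-one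
Product: 10 triethyl{[(1S,2R,5S,6S)-2-methyl-5-(prop-1-en-2-yl)-7-oxabicyclo[4.1.0]heptan-2-yl]oxy}silane, via magnesium alkoxide 9 (not isolated)
Conditions: MeMgBr, THF, −78 °C; then Et3SiOTf, 2,6-lutidine, −78 to 0 °C
Reagents that add atoms: methylmagnesium bromide, C[Mg]Br; triethylsilyl trifluoromethanesulfonate, CC[Si](CC)(CC)OS(=O)(=O)C(F)(F)F
Why: Grignard 1,2-addition to the 2,3-epoxy ketone from the face opposite the oxirane oxygen (magnesium bridges carbonyl and oxirane oxygen) sets C2 as R with the oxygen cis to the oxirane and methyl cis to isopropenyl, and the alkoxide is silylated in the same flask.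

**Step 6**
Reactants: 10 triethyl{[(1S,2R,5S,6S)-2-methyl-5-(prop-1-en-2-yl)-7-oxabicyclo[4.1.0]heptan-2-yl]oxy}silane
Product: 12 (1R,2R,5R)-2-methyl-5-(prop-1-en-2-yl)-2-[(triethylsilyl)oxy]cyclopentane-1-carbaldehyde, via iodohydrin magnesium salt 11 (not isolated)
Conditions: MgI2·OEt2 (1.5 equiv), toluene, 0 to 45 °C
Reagents that add atoms: none
Why: Proposed new method: iodide-relayed semipinacol ring contraction of a 2,3-epoxy-1-silyloxycyclohexane — MgI2 opens the oxirane of 10 at C6 (the carbon remote from the silyloxy carbon; trans-diaxial, inversion) to the iodohydrin magnesium alkoxide 11, whose conformer with equatorial C–I has the C1–C2 ring bond antiperiplanar to C–I, so the silyloxy-bearing carbon C2 shifts from C1 to C6 with a second inversion while C1 becomes the formyl carbon, which places CHO cis to isopropenyl and trans to OSiEt3 (net retention at C6, the opposite of the direct Lewis-acid epoxide rearrangement) and leaves C2 and C5 untouched; the closest known reactions are the lithium- or magnesium-halide-mediated ring contraction of cyclohexene oxide to cyclopentanecarbaldehyde through the halohydrin salt (Rickborn, Tiffeneau) and the Maruoka–Yamamoto rearrangement of epoxy silyl ethers, neither shown with a migrating ring silyloxy carbon.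

**Step 7**
Reactants: 12 (1R,2R,5R)-2-methyl-5-(prop-1-en-2-yl)-2-[(triethylsilyl)oxy]cyclopentane-1-carbaldehyde
Product: 13 triethyl{[(1R,2S,3R)-2-[(E)-2-iodoethenyl]-1-methyl-3-(prop-1-en-2-yl)cyclopentyl]oxy}silane
Conditions: CrCl2 (6 equiv), CHI3 (2 equiv), THF–1,4-dioxane, 0 °C to rt
Reagents that add atoms: iodoform, IC(I)I
Why: Takai olefination through a geminal dichromium reagent gives the E-iodoalkene under non-basic conditions, so the epimerisable formyl-bearing stereocentre is kept.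

**Step 8**
Reactants: 13 triethyl{[(1R,2S,3R)-2-[(E)-2-iodoethenyl]-1-methyl-3-(prop-1-en-2-yl)cyclopentyl]oxy}silane
Product: 14 {[(1R,2R,3R)-2-[(1E)-but-1-en-3-yn-1-yl]-1-methyl-3-(prop-1-en-2-yl)cyclopentyl]oxy}triethylsilane
Conditions: HC≡CMgBr, ZnBr2, Pd(PPh3)4 (5 mol %), THF, 0 °C to rt
Reagents that add atoms: ethynylmagnesium bromide, C#C[Mg]Br
Why: Negishi alkynylation with ethynylzinc bromide gives the terminal enyne directly with retention of the E geometry.

**Step 9**
Reactants: 15 (E)-1,2-dichloroethene (5 equiv); 16 ethynyltrimethylsilane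
Product: 17 [(3E)-4-chlorobut-3-en-1-yn-1-yl]trimethylsilane
Conditions: Pd(PPh3)4 (5 mol %), CuI (10 mol %), n-BuNH2, Et2O, rt
Reagents that add atoms: none
Why: Sonogashira mono-alkynylation of the dichloride with retention of geometry; excess dichloride suppresses the second coupling.

**Step 10**
Reactants: 14 {[(1R,2R,3R)-2-[(1E)-but-1-en-3-yn-1-yl]-1-methyl-3-(prop-1-en-2-yl)cyclopentyl]oxy}triethylsilane; 17 [(3E)-4-chlorobut-3-en-1-yn-1-yl]trimethylsilane
Product: 19 triethyl{[(1R,2R,3R)-1-methyl-2-[(1E,3E,5E)-3-methyl-8-(trimethylsilyl)octa-1,3,5-trien-7-yn-1-yl]-3-(prop-1-en-2-yl)cyclopentyl]oxy}silane, via alkenylalane 18 (not isolated)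
Conditions: Me3Al (2.5 equiv), Cp2ZrCl2 (0.25 equiv), ClCH2CH2Cl, rt; evaporate; then 17, ZnCl2 (0.3 equiv), Pd(P(t-Bu)3)2 (3 mol %), THF, rt to 40 °C
Reagents that add atoms: trimethylaluminium, C[Al](C)C
Why: Negishi Zr-catalysed methylalumination (syn, methyl to the internal carbon) fixes the E-trisubstituted C9=C10 bond, and Pd/Zn-cocatalysed alkenyl–alkenyl coupling with the activated chloroenyne proceeds with retention.

**Step 11**
Reactants: 19 triethyl{[(1R,2R,3R)-1-methyl-2-[(1E,3E,5E)-3-methyl-8-(trimethylsilyl)octa-1,3,5-trien-7-yn-1-yl]-3-(prop-1-en-2-yl)cyclopentyl]oxy}silane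
Product: 20 (1R,2R,3R)-1-methyl-2-[(1E,3E,5E)-3-methylocta-1,3,5-trien-7-yn-1-yl]-3-(prop-1-en-2-yl)cyclopentan-1-ol
Conditions: Bu4NF (3 equiv), THF, 0 °C to rt
Reagents that add atoms: none
Why: Fluoride-mediated desilylation cleaves both the alkynyl C–SiMe3 bond and the tertiary O–SiEt3 ether in one operation.

**Step 12**
Reactants: 21 5-bromo-2-methylpent-2-ene
Product: 22 6-methylhept-5-en-1-yne
Conditions: lithium acetylide–ethylenediamine, DMSO, 10 °C to rt
Reagents that add atoms: lithium acetylide–ethylenediamine complex, [Li]C#C.NCCN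
Why: SN2 alkylation of the acetylide by the primary bromide.

**Step 13**
Reactants: 22 6-methylhept-5-en-1-yne; 17 [(3E)-4-chlorobut-3-en-1-yn-1-yl]trimethylsilane
Product: 24 trimethyl[(3E,5E)-6,10-dimethylundeca-3,5,9-trien-1-yn-1-yl]silane, via alkenylalane 23 (not isolated)
Conditions: Me3Al (2 equiv), Cp2ZrCl2 (0.25 equiv), ClCH2CH2Cl, rt; evaporate; then 17, ZnCl2 (0.3 equiv), Pd(P(t-Bu)3)2 (3 mol %), THF, rt
Reagents that add atoms: trimethylaluminium, C[Al](C)C
Why: Zr-catalysed methylalumination then Negishi coupling, as in step 10, sets the E-trisubstituted alkene next to the chain end.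

**Step 14**
Reactants: 24 trimethyl[(3E,5E)-6,10-dimethylundeca-3,5,9-trien-1-yn-1-yl]silane
Product: 25 (3E,5E)-6,10-dimethylundeca-3,5,9-trien-1-yne
Conditions: K2CO3 (0.3 equiv), MeOH–THF, rt
Reagents that add atoms: none
Why: Methoxide-catalysed protodesilylation of the alkynylsilane.

**Step 15**
Reactants: 25 (3E,5E)-6,10-dimethylundeca-3,5,9-trien-1-yne; 17 [(3E)-4-chlorobut-3-en-1-yn-1-yl]trimethylsilane
Product: 27 trimethyl[(3E,5E,7E,9E)-6,10,14-trimethylpentadeca-3,5,7,9,13-pentaen-1-yn-1-yl]silane, via alkenylalane 26 (not isolated)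
Conditions: Me3Al (2 equiv), Cp2ZrCl2 (0.25 equiv), ClCH2CH2Cl, rt; evaporate; then 17, ZnCl2 (0.3 equiv), Pd(P(t-Bu)3)2 (3 mol %), THF, rt
Reagents that add atoms: trimethylaluminium, C[Al](C)C
Why: Second methylalumination/Negishi coupling cycle, with the same regio- and stereocontrol as step 13.

**Step 16**
Reactants: 27 trimethyl[(3E,5E,7E,9E)-6,10,14-trimethylpentadeca-3,5,7,9,13-pentaen-1-yn-1-yl]silane
Product: 28 (3E,5E,7E,9E)-6,10,14-trimethylpentadeca-3,5,7,9,13-pentaen-1-yne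
Conditions: K2CO3 (0.3 equiv), MeOH–THF, rt, dark
Reagents that add atoms: none
Why: Methoxide-catalysed protodesilylation of the alkynylsilane.

**Step 17**
Reactants: 28 (3E,5E,7E,9E)-6,10,14-trimethylpentadeca-3,5,7,9,13-pentaen-1-yne; 15 (E)-1,2-dichloroethene (10 equiv)
Product: 30 (1E,3E,5E,7E,9E,11E)-1-chloro-4,8,12,16-tetramethylheptadeca-1,3,5,7,9,11,15-heptaene, via alkenylalane 29 (not isolated)
Conditions: Me3Al (2 equiv), Cp2ZrCl2 (0.25 equiv), ClCH2CH2Cl, rt; evaporate; then 15, ZnCl2 (0.3 equiv), Pd(PPh3)4 (5 mol %), THF, rt, dark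
Reagents that add atoms: trimethylaluminium, C[Al](C)C
Why: Methylalumination then Pd-catalysed mono-coupling with excess (E)-dichloroethene (Negishi-type coupling, retention); the chlorodiene product is much less reactive than the dichloride with this catalyst.

**Step 18**
Reactants: 20 (1R,2R,3R)-1-methyl-2-[(1E,3E,5E)-3-methylocta-1,3,5-trien-7-yn-1-yl]-3-(prop-1-en-2-yl)cyclopentan-1-ol; 30 (1E,3E,5E,7E,9E,11E)-1-chloro-4,8,12,16-tetramethylheptadeca-1,3,5,7,9,11,15-heptaene
Product: 32 CNP0222499.3, (1R,2R,3R)-1-methyl-3-(prop-1-en-2-yl)-2-[(1E,3E,5E,7E,9E,11E,13E,15E,17E,19E)-3,7,12,16,20,24-hexamethylpentacosa-1,3,5,7,9,11,13,15,17,19,23-undecaen-1-yl]cyclopentan-1-ol, via alkenylalane 31 (not isolated)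
Conditions: Me3Al (3.5 equiv), Cp2ZrCl2 (0.3 equiv), ClCH2CH2Cl, rt; evaporate; then 30, ZnCl2 (0.3 equiv), Pd(P(t-Bu)3)2 (5 mol %), THF, rt to 45 °C, dark; aq. NaHCO3
Reagents that add atoms: trimethylaluminium, C[Al](C)C
Why: The free tertiary alcohol is masked in situ as its dimethylaluminium alkoxide, Zr-catalysed methylalumination sets the E C13=C14 bond, and Negishi alkenyl–alkenyl coupling with the chloropolyene joins the halves with retention at both alkenes.

**Compound list**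

1 | 2-(trimethylsilyloxy)buta-1,3-diene | C=CC(=C)O[Si](C)(C)C | starting material
2 | but-3-en-2-one | CC(=O)C=C | starting material
3 | rac-1-[4-(trimethylsilyloxy)cyclohex-3-en-1-yl]ethan-1-one | CC(=O)C1CCC(O[Si](C)(C)C)=CC1 | intermediate
4 | rac-trimethyl{[4-(prop-1-en-2-yl)cyclohex-1-en-1-yl]oxy}silane | CC(=C)C1CCC(O[Si](C)(C)C)=CC1 | intermediate (not isolated)
5 | 4-(prop-1-en-2-yl)cyclohexan-1-one | CC(=C)C1CCC(=O)CC1 | intermediate
6 | lithium (4R)-4-(prop-1-en-2-yl)cyclohex-1-en-1-olate | CC(=C)[C@@H]1CCC(O[Li])=CC1 | intermediate (not isolated)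
7 | (4R)-4-(prop-1-en-2-yl)cyclohex-2-en-1-one | CC(=C)[C@@H]1CCC(=O)C=C1 | intermediate
8 | (1S,5S,6S)-5-(prop-1-en-2-yl)-7-oxabicyclo[4.1.0]heptan-2-one | CC(=C)[C@@H]1CCC(=O)[C@H]2O[C@@H]12 | intermediate
9 | bromomagnesium (1S,2R,5S,6S)-2-methyl-5-(prop-1-en-2-yl)-7-oxabicyclo[4.1.0]heptan-2-olate | CC(=C)[C@@H]1CC[C@@](C)(O[Mg]Br)[C@H]2O[C@@H]12 | intermediate (not isolated)
10 | triethyl{[(1S,2R,5S,6S)-2-methyl-5-(prop-1-en-2-yl)-7-oxabicyclo[4.1.0]heptan-2-yl]oxy}silane | CC(=C)[C@@H]1CC[C@@](C)(O[Si](CC)(CC)CC)[C@H]2O[C@@H]12 | intermediate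
11 | iodomagnesium (1R,2R,3S,6R)-2-iodo-6-methyl-3-(prop-1-en-2-yl)-6-[(triethylsilyl)oxy]cyclohexan-1-olate | CC(=C)[C@@H]1CC[C@@](C)(O[Si](CC)(CC)CC)[C@@H](O[Mg]I)[C@@H]1I | intermediate (not isolated)
12 | (1R,2R,5R)-2-methyl-5-(prop-1-en-2-yl)-2-[(triethylsilyl)oxy]cyclopentane-1-carbaldehyde | C=C(C)[C@@H]1CC[C@@](C)(O[Si](CC)(CC)CC)[C@@H]1C=O | intermediate
13 | triethyl{[(1R,2S,3R)-2-[(E)-2-iodoethenyl]-1-methyl-3-(prop-1-en-2-yl)cyclopentyl]oxy}silane | C=C(C)[C@@H]1CC[C@@](C)(O[Si](CC)(CC)CC)[C@@H]1/C=C/I | intermediate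
14 | {[(1R,2R,3R)-2-[(1E)-but-1-en-3-yn-1-yl]-1-methyl-3-(prop-1-en-2-yl)cyclopentyl]oxy}triethylsilane | C=C(C)[C@@H]1CC[C@@](C)(O[Si](CC)(CC)CC)[C@@H]1/C=C/C#C | intermediate
15 | (E)-1,2-dichloroethene | Cl/C=C/Cl | starting material
16 | ethynyltrimethylsilane | C#C[Si](C)(C)C | starting material
17 | [(3E)-4-chlorobut-3-en-1-yn-1-yl]trimethylsilane | Cl/C=C/C#C[Si](C)(C)C | intermediate
18 | dimethyl{(1E,3E)-2-methyl-4-[(1R,2R,5R)-2-methyl-5-(prop-1-en-2-yl)-2-[(triethylsilyl)oxy]cyclopentyl]buta-1,3-dien-1-yl}alumane | C=C(C)[C@@H]1CC[C@@](C)(O[Si](CC)(CC)CC)[C@@H]1/C=C/C(C)=C/[Al](C)C | intermediate (not isolated)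
19 | triethyl{[(1R,2R,3R)-1-methyl-2-[(1E,3E,5E)-3-methyl-8-(trimethylsilyl)octa-1,3,5-trien-7-yn-1-yl]-3-(prop-1-en-2-yl)cyclopentyl]oxy}silane | C=C(C)[C@@H]1CC[C@@](C)(O[Si](CC)(CC)CC)[C@@H]1/C=C/C(C)=C/C=C/C#C[Si](C)(C)C | intermediate
20 | (1R,2R,3R)-1-methyl-2-[(1E,3E,5E)-3-methylocta-1,3,5-trien-7-yn-1-yl]-3-(prop-1-en-2-yl)cyclopentan-1-ol | C=C(C)[C@@H]1CC[C@@](C)(O)[C@@H]1/C=C/C(C)=C/C=C/C#C | intermediate
21 | 5-bromo-2-methylpent-2-ene | CC(C)=CCCBr | starting material
22 | 6-methylhept-5-en-1-yne | CC(C)=CCCC#C | intermediate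
23 | [(1E)-2,6-dimethylhepta-1,5-dien-1-yl]dimethylalumane | CC(C)=CCC/C(C)=C/[Al](C)C | intermediate (not isolated)
24 | trimethyl[(3E,5E)-6,10-dimethylundeca-3,5,9-trien-1-yn-1-yl]silane | CC(C)=CCC/C(C)=C/C=C/C#C[Si](C)(C)C | intermediate
25 | (3E,5E)-6,10-dimethylundeca-3,5,9-trien-1-yne | CC(C)=CCC/C(C)=C/C=C/C#C | intermediate
26 | dimethyl[(1E,3E,5E)-2,6,10-trimethylundeca-1,3,5,9-tetraen-1-yl]alumane | CC(C)=CCC/C(C)=C/C=C/C(C)=C/[Al](C)C | intermediate (not isolated)
27 | trimethyl[(3E,5E,7E,9E)-6,10,14-trimethylpentadeca-3,5,7,9,13-pentaen-1-yn-1-yl]silane | CC(C)=CCC/C(C)=C/C=C/C(C)=C/C=C/C#C[Si](C)(C)C | intermediate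
28 | (3E,5E,7E,9E)-6,10,14-trimethylpentadeca-3,5,7,9,13-pentaen-1-yne | CC(C)=CCC/C(C)=C/C=C/C(C)=C/C=C/C#C | intermediate
29 | dimethyl[(1E,3E,5E,7E,9E)-2,6,10,14-tetramethylpentadeca-1,3,5,7,9,13-hexaen-1-yl]alumane | CC(C)=CCC/C(C)=C/C=C/C(C)=C/C=C/C(C)=C/[Al](C)C | intermediate (not isolated)
30 | (1E,3E,5E,7E,9E,11E)-1-chloro-4,8,12,16-tetramethylheptadeca-1,3,5,7,9,11,15-heptaene | CC(C)=CCC/C(C)=C/C=C/C(C)=C/C=C/C(C)=C/C=C/Cl | intermediate
31 | {(1E,3E,5E,7E)-8-[(1R,2R,5R)-2-[(dimethylalumanyl)oxy]-2-methyl-5-(prop-1-en-2-yl)cyclopentyl]-2,6-dimethylocta-1,3,5,7-tetraen-1-yl}dimethylalumane | C=C(C)[C@@H]1CC[C@@](C)(O[Al](C)C)[C@@H]1/C=C/C(C)=C/C=C/C(C)=C/[Al](C)C | intermediate (not isolated)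
32 | CNP0222499.3, (1R,2R,3R)-1-methyl-3-(prop-1-en-2-yl)-2-[(1E,3E,5E,7E,9E,11E,13E,15E,17E,19E)-3,7,12,16,20,24-hexamethylpentacosa-1,3,5,7,9,11,13,15,17,19,23-undecaen-1-yl]cyclopentan-1-ol | C=C(C)[C@@H]1CC[C@@](C)(O)[C@@H]1/C=C/C(C)=C/C=C/C(C)=C/C=C/C=C(C)/C=C/C=C(C)/C=C/C=C(\C)CCC=C(C)C | target

**Step count and risks**

Total: 18 steps. Longest linear sequence: 11 steps (steps 1–8, 10, 11, 18).

The three steps most likely to fail:

Step 6 (the proposed new ring contraction). Possible failures are halide attack at the wrong oxirane carbon, a stalled or re-closing iodohydrin, 1,2-O-to-O silyl shift in 11, or leakage into the direct Lewis-acid pathway that gives the C1 epimer. The fallback uses known chemistry, sets out from 10 and returns at 12. Azidolysis of 10 (NaN3, NH4Cl, aq. MeOH, 70 °C; trans-diaxial attack at the same carbon) gives (1S,2R,3S,6R)-2-azido-6-methyl-3-(prop-1-en-2-yl)-6-[(triethylsilyl)oxy]cyclohexan-1-ol F1. Staudinger reduction (PPh3, THF–H2O) gives (1S,2R,3S,6R)-2-amino-6-methyl-3-(prop-1-en-2-yl)-6-[(triethylsilyl)oxy]cyclohexan-1-ol F2. Nitrous acid deamination (NaNO2, aq. AcOH, 0 °C) is the classical Tiffeneau–Demjanov-type semipinacol ring contraction of a trans-2-aminocyclohexanol: the equatorial diazonium conformer loses N2 with shift of the same ring bond, giving 12 with the same stereochemical outcome. Epoxide formed from the diaxial conformer is recycled, and any lost silyl group is put back with Et3SiOTf.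

Step 3 (desymmetrising deprotonation and one-flask dehydrogenation). Possible failures are an ee below about 90%, enolate equilibration before oxidation, or interception of the sulfinimidoyl chloride by the amine. Material of insufficient ee can be enriched at 7 by chromatography on a chiral phase. The fallback moves the stereo-defining event to the cycloaddition; it sets out from 1 and 2 and returns at 7. A Diels–Alder reaction catalysed by a chiral cationic oxazaborolidinium triflimide (CH2Cl2, −78 °C, catalyst enantiomer chosen for the R adduct) gives 1-[(1R)-4-(trimethylsilyloxy)cyclohex-3-en-1-yl]ethan-1-one F3. Salt-free Wittig methylenation with non-aqueous work-up gives trimethyl{[(4R)-4-(prop-1-en-2-yl)cyclohex-1-en-1-yl]oxy}silane F4. Saegusa–Ito oxidation (Pd(OAc)2, MeCN, rt) then gives 7.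

Step 18 (final union). Possible failures are slow oxidative addition of the electron-rich chloropolyene 30, E/Z erosion, or decomposition of the polyene in the presence of aluminium residues. The fallback is a Stille union; it sets out from 20 and 28 and returns at 32. Methylalumination of 20 followed by I2 (THF, −30 °C) gives (1R,2R,3R)-2-[(1E,3E,5E,7E)-8-iodo-3,7-dimethylocta-1,3,5,7-tetraen-1-yl]-1-methyl-3-(prop-1-en-2-yl)cyclopentan-1-ol F5. The same sequence on 28 gives (1E,3E,5E,7E,9E)-1-iodo-2,6,10,14-tetramethylpentadeca-1,3,5,7,9,13-hexaene F6. Stille coupling of F6 with excess (E)-1,2-bis(tributylstannyl)ethene (Pd(PPh3)4, DMF, rt) gives tributyl[(1E,3E,5E,7E,9E,11E)-4,8,12,16-tetramethylheptadeca-1,3,5,7,9,11,15-heptaen-1-yl]stannane F7. A second Stille coupling of F7 with F5 (Pd2(dba)3, AsPh3, NMP, rt, dark) gives 32.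

**Further compounds**

F1 | step 6 | (1S,2R,3S,6R)-2-azido-6-methyl-3-(prop-1-en-2-yl)-6-[(triethylsilyl)oxy]cyclohexan-1-ol | CC(=C)[C@@H]1CC[C@@](C)(O[Si](CC)(CC)CC)[C@@H](O)[C@@H]1N=[N+]=[N-]
F2 | step 6 | (1S,2R,3S,6R)-2-amino-6-methyl-3-(prop-1-en-2-yl)-6-[(triethylsilyl)oxy]cyclohexan-1-ol | CC(=C)[C@@H]1CC[C@@](C)(O[Si](CC)(CC)CC)[C@@H](O)[C@@H]1N
F3 | step 3 | 1-[(1R)-4-(trimethylsilyloxy)cyclohex-3-en-1-yl]ethan-1-one | CC(=O)[C@@H]1CCC(O[Si](C)(C)C)=CC1
F4 | step 3 | trimethyl{[(4R)-4-(prop-1-en-2-yl)cyclohex-1-en-1-yl]oxy}silane | CC(=C)[C@@H]1CCC(O[Si](C)(C)C)=CC1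
F5 | step 18 | (1R,2R,3R)-2-[(1E,3E,5E,7E)-8-iodo-3,7-dimethylocta-1,3,5,7-tetraen-1-yl]-1-methyl-3-(prop-1-en-2-yl)cyclopentan-1-ol | C=C(C)[C@@H]1CC[C@@](C)(O)[C@@H]1/C=C/C(C)=C/C=C/C(C)=C/I
F6 | step 18 | (1E,3E,5E,7E,9E)-1-iodo-2,6,10,14-tetramethylpentadeca-1,3,5,7,9,13-hexaene | CC(C)=CCC/C(C)=C/C=C/C(C)=C/C=C/C(C)=C/I
F7 | step 18 | tributyl[(1E,3E,5E,7E,9E,11E)-4,8,12,16-tetramethylheptadeca-1,3,5,7,9,11,15-heptaen-1-yl]stannane | CC(C)=CCC/C(C)=C/C=C/C(C)=C/C=C/C(C)=C/C=C/[Sn](CCCC)(CCCC)CCCC
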